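**Retrosynthetic overview**
1. The target is (1S,2S,5R,6R)-2,6-diaryl-3,7-dioxabicyclo[3.3.0]octan-1-ol with both aryl groups endo (trans to the bridgehead OH/H); both benzylic C–H bonds are made last, by hydride delivery to the convex face of a bis-hemiketal.
2. The bis-hemiketal comes from two aryllithium additions to a hydroxylated cis-fused bis-γ-lactone; the aryl unit comes from catechol (methylation, para-bromination, silylation).
3. The bis-lactone comes from α-methylene paraconic acid by dihydroxylation and lactonisation (tertiary OH, second ring); the methylene carbon is formaldehyde.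
4. (R)-Paraconic acid comes from 3-oxocyclobutanecarboxylic acid by an enantioselective Baeyer–Villiger ring expansion (cyclobutanone to γ-lactone): the key step, which forms the first ring and the stereocentre that controls all others.
5. Ring order: γ-lactone (ring expansion), then second γ-lactone, then both lactones are converted into the two 2-aryl tetrahydrofuran rings.

Assumption: in step 3 the catalyst antipode that gives the (R)-lactone is used (sense of induction to be assigned against known (R)-paraconic acid); core numbering is C1 = C–OH bridgehead, C2 and C6 = aryl carbons, O3 and O7 = ring oxygens, C5 = C–H bridgehead.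

**Route**

Step 1
Reactants: 1 catechol
Product: 2 guaiacol (2-methoxyphenol)
Conditions: MeI (1.0 equiv), K2CO3 (1.0 equiv), acetone, 56 °C
Reagents that add atoms: iodomethane, CI
Why: Williamson mono-O-methylation; with one equivalent of MeI the mono-ether is the main product and is separated from catechol and veratrole by extraction and distillation; no stereocentre.

Step 2
Reactants: 2 guaiacol
Product: 4 (4-bromo-2-methoxyphenoxy)(tert-butyl)dimethylsilane, via 4-bromo-2-methoxyphenol 3 (not isolated)
Conditions: NBS (1.0 equiv), DMF, 0 °C; then imidazole (2.5 equiv), TBSCl (1.2 equiv), 23 °C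
Reagents that add atoms: N-bromosuccinimide, O=C1CCC(=O)N1Br; tert-butyldimethylsilyl chloride, CC(C)(C)[Si](C)(C)Cl
Why: Electrophilic aromatic bromination with NBS in DMF goes para to the free phenol (the stronger donor), and silylation of the crude phenol in the same pot masks the acidic OH for the later halogen–lithium exchange.

Step 3
Reactants: 5 3-oxocyclobutane-1-carboxylic acid
Product: 6 (R)-paraconic acid [(3R)-5-oxotetrahydrofuran-3-carboxylic acid]
Conditions: 30% aq. H2O2 (1.5 equiv), TRIP [3,3'-bis(2,4,6-triisopropylphenyl)-1,1'-binaphthyl-2,2'-diyl hydrogen phosphate] (10 mol %, enantiomer giving 6), CHCl3, −40 °C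
Reagents that add atoms: hydrogen peroxide, OO
Why: Proposed new method: enantioselective Baeyer–Villiger desymmetrisation of a free 3-carboxy cyclobutanone, in which the chiral phosphoric acid is expected to pair with the substrate CO2H (acid–acid heterodimer) while activating H2O2 addition to the strained ketone, so that in the chiral Criegee adduct only one of the two enantiotopic CH2 groups (the one antiperiplanar to the O–O bond) undergoes the 1,2-shift to oxygen, expanding the four-membered ring to the γ-lactone and setting the (R) centre; the closest known reaction type is the chiral phosphoric acid/H2O2 Baeyer–Villiger oxidation of 3-aryl- and 3-alkylcyclobutanones.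

Step 4
Reactants: 6 (R)-paraconic acid; 7 formaldehyde
Product: 9 (3R)-4-methylene-5-oxotetrahydrofuran-3-carboxylic acid, via diacid 8 (not isolated)
Conditions: MeOMgOCO2Me (2 M in DMF), 130 °C; aq. HCl; then 37% aq. HCHO, N-methylaniline, NaOAc, AcOH, 23 °C
Reagents that add atoms: none
Why: Stiles carboxylation at the only lactone α-CH2 followed by decarboxylative Mannich methylenation (Johnson α-methylenation, precedented on paraconic acids); the carboxylate-bearing stereocentre is not enolised.

Step 5
Reactants: 9 (3R)-4-methylene-5-oxotetrahydrofuran-3-carboxylic acid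
Product: 11 (1S,5S)-1-hydroxy-3,7-dioxabicyclo[3.3.0]octane-2,6-dione, via dihydroxy acid 10 (not isolated)
Conditions: K2OsO2(OH)4 (1 mol %), NMO (1.3 equiv), citric acid (0.75 equiv), t-BuOH/H2O, 23 °C; then TsOH (5 mol %), MeCN, 50 °C
Reagents that add atoms: N-methylmorpholine N-oxide, C[N+]1([O-])CCOCC1; water, O
Why: Upjohn dihydroxylation under the citric acid conditions for electron-poor alkenes adds anti to the neighbouring CO2H, which puts the new CH2OH cis to that acid so that lactonisation closes the second ring and fixes the tertiary OH (1S) cis to the bridgehead H; the crystalline bis-lactone allows an ee upgrade.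

Step 6
Reactants: 11 (1S,5S)-1-hydroxy-3,7-dioxabicyclo[3.3.0]octane-2,6-dione; 4 (4-bromo-2-methoxyphenoxy)(tert-butyl)dimethylsilane (3.4 equiv)
Product: 13 bis-hemiketal (1S,5S)-2,6-bis[4-(tert-butyldimethylsilyloxy)-3-methoxyphenyl]-3,7-dioxabicyclo[3.3.0]octane-1,2,6-triol, via aryllithium 12 (not isolated)
Conditions: 4, n-BuLi (3.3 equiv), THF, −78 °C; then 11, −78 to −40 °C; aq. NH4Cl
Reagents that add atoms: none
Why: Bromine–lithium exchange, then addition of the aryllithium to each γ-lactone stopping at the lactolate (as in C-aryl glycoside synthesis); one equivalent is spent on the tertiary OH, and the hemiketal carbons are formed as anomer mixtures that are erased in step 7.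

Step 7
Reactants: 13 bis-hemiketal
Product: 14 (1S,2S,5R,6R)-2,6-bis[4-(tert-butyldimethylsilyloxy)-3-methoxyphenyl]-3,7-dioxabicyclo[3.3.0]octan-1-ol
Conditions: Et3SiH (6 equiv), BF3·OEt2 (4 equiv), CH2Cl2, −78 to −40 °C; Et3N quench
Reagents that add atoms: none
Why: Ionic hydrogenation of aryl hemiketals (Kishi-type lactol reduction): each aryl-stabilised bicyclic oxocarbenium ion takes hydride on the convex face, cis to the bridgehead OH or H, which sets C2 (S) and C6 (R) with both aryl groups endo; the low temperature limits epimerisation and over-reduction of the benzylic ethers.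

Step 8
Reactants: 14 bis-silyl ether
Product: 15 (1S,2S,5R,6R)-2,6-bis(4-hydroxy-3-methoxyphenyl)-3,7-dioxabicyclo[3.3.0]octan-1-ol (target)
Conditions: Bu4NF (2.2 equiv), AcOH (2.2 equiv), THF, 0 °C
Reagents that add atoms: none
Why: Fluoride cleavage of the aryl silyl ethers, buffered with AcOH so that the para-hydroxybenzylic ethers are not opened or epimerised; no stereocentre is touched.

**Compound list**
1 | catechol (benzene-1,2-diol) | Oc1ccccc1O | starting material
2 | guaiacol (2-methoxyphenol) | COc1ccccc1O | intermediate
3 | 4-bromo-2-methoxyphenol | COc1cc(Br)ccc1O | intermediate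
4 | (4-bromo-2-methoxyphenoxy)(tert-butyl)dimethylsilane | COc1cc(Br)ccc1O[Si](C)(C)C(C)(C)C | intermediate
5 | 3-oxocyclobutane-1-carboxylic acid | OC(=O)C1CC(=O)C1 | starting material
6 | (R)-paraconic acid, (3R)-5-oxotetrahydrofuran-3-carboxylic acid | OC(=O)[C@H]1COC(=O)C1 | intermediate
7 | formaldehyde | C=O | starting material
8 | (3R)-5-oxotetrahydrofuran-3,4-dicarboxylic acid (C4 epimers; magnesium chelate in the flask) | OC(=O)[C@H]1COC(=O)C1C(=O)O | intermediate
9 | (3R)-4-methylene-5-oxotetrahydrofuran-3-carboxylic acid | OC(=O)[C@H]1COC(=O)C1=C | intermediate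
10 | (3S,4S)-4-hydroxy-4-(hydroxymethyl)-5-oxotetrahydrofuran-3-carboxylic acid | OC(=O)[C@H]1COC(=O)[C@@]1(O)CO | intermediate
11 | (1S,5S)-1-hydroxy-3,7-dioxabicyclo[3.3.0]octane-2,6-dione (cis-fused bis-γ-lactone) | O=C1OC[C@@H]2C(=O)OC[C@]12O | intermediate
12 | [4-(tert-butyldimethylsilyloxy)-3-methoxyphenyl]lithium | [Li]c1ccc(O[Si](C)(C)C(C)(C)C)c(OC)c1 | intermediate
13 | (1S,5S)-2,6-bis[4-(tert-butyldimethylsilyloxy)-3-methoxyphenyl]-3,7-dioxabicyclo[3.3.0]octane-1,2,6-triol (bis-hemiketal, anomers at C2 and C6 not defined) | OC1(c3ccc(O[Si](C)(C)C(C)(C)C)c(OC)c3)OC[C@@H]2C(O)(c4ccc(O[Si](C)(C)C(C)(C)C)c(OC)c4)OC[C@]12O | intermediate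
14 | (1S,2S,5R,6R)-2,6-bis[4-(tert-butyldimethylsilyloxy)-3-methoxyphenyl]-3,7-dioxabicyclo[3.3.0]octan-1-ol | COc1cc([C@@H]2OC[C@@]3(O)[C@@H]2CO[C@H]3c2ccc(O[Si](C)(C)C(C)(C)C)c(OC)c2)ccc1O[Si](C)(C)C(C)(C)C | intermediate
15 | (1S,2S,5R,6R)-2,6-bis(4-hydroxy-3-methoxyphenyl)-3,7-dioxabicyclo[3.3.0]octan-1-ol | COc1cc([C@@H]2OC[C@@]3(O)[C@@H]2CO[C@H]3c2ccc(O)c(OC)c2)ccc1O | target

**Step count and risks**
Total step count: 8. Longest linear sequence: 6 steps (5 → 6 → 9 → 11 → 13 → 14 → 15; steps 3 to 8). The aryl branch (steps 1 and 2) joins at step 6.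

Three steps most likely to fail:

Step 3 (the proposed new step; risk: low ee or racemic background oxidation promoted by the substrate's own acid). Fallback with known chemistry: setting out from 5, uncatalysed Baeyer–Villiger oxidation with 30% H2O2 in AcOH at 23 °C gives racemic paraconic acid F1. Classical resolution with 1-phenylethylamine (enantiomer whose (R)-acid salt is the less soluble one) gives the crystalline diastereomeric salt 1-phenylethylammonium (R)-paraconate F2. Aqueous HCl then liberates the acid, and the route is rejoined at 6.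

Step 6 (risk: over-addition to an opened lactolate, or sluggish second addition next to the alkoxide). Fallback: setting out from 11, both lactones are opened with AlMe3 and MeNH(OMe)·HCl in CH2Cl2 at 0 °C to the bis-Weinreb amide (2S,3S)-2-hydroxy-2,3-bis(hydroxymethyl)-N1,N4-dimethoxy-N1,N4-dimethylbutanediamide F3. Its three OH groups are deprotonated with i-PrMgCl (3 equiv), and aryllithium 12 (2.4 equiv, −78 to 0 °C) then adds once to each amide, the chelated tetrahedral intermediates blocking a second addition. On NH4Cl quench the diketone triol closes to the bis-hemiketal, and the route is rejoined at 13.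

Step 7 (risk: epimerisation of the endo aryl ethers or reductive opening of the benzylic C–O bonds under the Lewis acid). Fallback: setting out from 13, the open-chain aryl ketone forms are reduced under reagent control with BH3·SMe2 and 2-methyl-CBS-oxazaborolidine (enantiomer chosen for the configuration of F4) to the pentaol (1S,2S,3R,4R)-1,4-bis[4-(tert-butyldimethylsilyloxy)-3-methoxyphenyl]-2,3-bis(hydroxymethyl)butane-1,2,4-triol F4. The two primary OH groups are sulfonylated selectively with 2,4,6-triisopropylbenzenesulfonyl chloride in pyridine to give the bis-sulfonate F5. NaH in THF at 0 °C closes both rings by 5-exo-tet Williamson etherification at the CH2 carbons, with retention at the carbinol centres, and the route is rejoined at 14.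

**Further compounds**
F1 | step 3 | racemic paraconic acid (5-oxotetrahydrofuran-3-carboxylic acid) | OC(=O)C1COC(=O)C1
F2 | step 3 | 1-phenylethylammonium (R)-paraconate (the structure does not show the hand of the amine) | CC([NH3+])c1ccccc1.[O-]C(=O)[C@H]1COC(=O)C1
F3 | step 6 | (2S,3S)-2-hydroxy-2,3-bis(hydroxymethyl)-N1,N4-dimethoxy-N1,N4-dimethylbutanediamide | CON(C)C(=O)[C@@](O)(CO)[C@H](CO)C(=O)N(C)OC
F4 | step 7 | (1S,2S,3R,4R)-1,4-bis[4-(tert-butyldimethylsilyloxy)-3-methoxyphenyl]-2,3-bis(hydroxymethyl)butane-1,2,4-triol | COc1cc(ccc1O[Si](C)(C)C(C)(C)C)[C@H](O)[C@@](O)(CO)[C@H](CO)[C@@H](O)c1ccc(O[Si](C)(C)C(C)(C)C)c(OC)c1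
F5 | step 7 | bis(2,4,6-triisopropylbenzenesulfonate) of F4 at the two primary hydroxyls | COc1cc(ccc1O[Si](C)(C)C(C)(C)C)[C@H](O)[C@@](O)(COS(=O)(=O)c2c(C(C)C)cc(C(C)C)cc2C(C)C)[C@H](COS(=O)(=O)c3c(C(C)C)cc(C(C)C)cc3C(C)C)[C@@H](O)c4ccc(O[Si](C)(C)C(C)(C)C)c(OC)c4
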